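All runs were generated by integration with constants of no real substance; scatter was added.

Do not take a flat curve of target for proof of what stopped it.

| setting | blue | teal | south-west | south | south-east | north-west | west | north |
|---|---|---|---|---|---|---|---|---|
| substrate | 0.25 M | 0.25 M | 0.25 M | 0.25 M | 0.25 M | 0.25 M | 0.25 M | 0.25 M |
| partner | 1.3 equiv | 1.3 equiv | 1.30 equiv | 1.30 equiv | 1.30 equiv | 1.30 equiv | 1.30 equiv | 1.30 equiv |
| capture agent | 0.025 M | 0.025 M | 0.0250 M | 0.0250 M | 0.0250 M | 0.0250 M | 0.0250 M | 0.0250 M |
| free catalyst | 1.1 mol% | 17 mol% | 6.3 mol% | 2 mol% | 4 mol% | 12 mol% | 3 mol% | 25 mol% |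
| remark | run made earlier | run made earlier |  |  |  |  |  |  |
| time |  |  | 12 h | 12 h | 12 h | 12 h | 12 h | 12 h |

| run | time / h | target / % |
|---|---|---|
| blue | 0.500 | 0.9 |
| blue | 0.667 | 3.6 |
| blue | 1.00 | 4.3 |
| blue | 1.50 | 4.3 |
| blue | 2.50 | 5.2 |
| blue | 4.00 | 6.6 |
| blue | 6.00 | 4.2 |
| teal | 0.500 | 23.9 |
| teal | 0.667 | 31.4 |
| teal | 1.00 | 41.5 |
| teal | 1.50 | 49.6 |
| teal | 2.50 | 62.6 |
| teal | 4.00 | 61.1 |
| teal | 6.00 | 62.8 |

(each reading ± 1 percentage point)

- the flasks by amount of target, in percent of the substrate charged, highest first, at 12 h (south-west / south / south-east / north-west / west / north)
- the amount of target, in percent of the substrate charged of the flask you put first, at 12 h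
- the amount of target, in percent of the substrate charged of the flask you put last, at 12 h

- the numbers in the tables scatter by 1 percentage point (one standard deviation)

Begin with the bench rule: a catalyst gives a fixed number of turnovers, so target on the plateau goes with the loading. Take the last three teal readings, which lie flat within their scatter, and divide their mean by the teal loading:

turnovers = 3.66

Call this the plateau turnover number, target on the flat part per catalyst charged. Blue's last four readings give 4.61, a loose figure, because a scatter of 1 percentage point sits on a very low plateau. Now multiply by the loadings at the two ends:

south: 7.31% of the substrate charged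

north: 91.4% of the substrate charged

The rule ranks the flasks by loading, highest first.

Next find its border. Suppose capture agent is what ends the catalyst, one for each. That needs capture agent per catalyst charged above one, and this ratio is 9.09 in blue but 0.588 in teal, 5.00 in south and 0.400 in north. Teal lies past the border and still goes flat, so its plateau needs another explanation. The north figure also comes close to the whole charge of substrate, the limiting reagent at 1.30 equiv of partner. Commit, then, to the south figure, and hold the north figure as an upper estimate.

The forecast, reasoning that “the catalyst dies after a limited number of turnovers”, gave north > north-west > south-west > south-east > west > south with 72% and 9.5%, lower than my north figure and higher than my south figure.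

The flasks give north > north-west > south-west > south-east > west > south, with 73.2% in north and 7.62% in south.

    substrate + free catalyst → catalyst intermediate A (k = 1.20 L mol⁻¹ min⁻¹)
    partner + catalyst intermediate A → catalyst intermediate B (k = 1.70 L mol⁻¹ min⁻¹)
    catalyst intermediate B ⇌ released group + catalyst intermediate C (K = 0.0400 M, k = 0.440 min⁻¹)
    catalyst intermediate C → free catalyst + target (k = 0.430 min⁻¹)
    capture agent + catalyst intermediate C → trapped intermediate (k = 0.530 L mol⁻¹ min⁻¹)
    substrate + target → side product (k = 0.0660 L mol⁻¹ min⁻¹)

North stands at 2.93 of target per catalyst charged against the 3.66 carried, so the rule overshoots there by 18 points. Remove the step substrate + target → side product and north gives 97.4% instead of 73.2%, so that step is the main reason for the target missing there.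

Now read south at 3.0 h: the carried number times the south loading gives 7.31%. The computed reading is 8.25%, with 61.6% of the substrate still present.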